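Readings first.

| flask | starting material | second substrate | enzyme | remark | time |
|---|---|---|---|---|---|
| elm | 0.16 M | 1.1 equiv | 9.5 × 10⁻⁴ mol% | run made earlier |  |
| ash | 0.16 M | 1.1 equiv | 6.4 × 10⁻⁴ mol% | run made earlier |  |
| cedar | 0.16 M | 1.1 equiv | 0.0014 mol% | run made earlier |  |
| alder | 0.16 M | 2.2 equiv | 9.5 × 10⁻⁴ mol% | run made earlier |  |
| winter | 0.16 M | 1.10 equiv (fed, over 1.5 h) | 9.5 × 10⁻⁴ mol% | all else is in the flask from the start; the feed brings no volume worth counting | 4.0 h |
| noon | 0.16 M (in portions, 3, over 1.5 h) | 1.10 equiv | 9.5 × 10⁻⁴ mol% | first portion at the start, last at 1.5 h | 4.0 h |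
| dawn | 0.16 M | 1.10 equiv | 9.5 × 10⁻⁴ mol% | everything together at the start | 4.0 h |
| midnight | 0.16 M (fed, over 1.5 h) | 1.10 equiv | 9.5 × 10⁻⁴ mol% | all else is in the flask from the start; the feed brings no volume worth counting | 4.0 h |

| elm: time / h | elm: product / % | ash: time / h | ash: product / % | cedar: time / h | cedar: product / % | alder: time / h | alder: product / % |
|---|---|---|---|---|---|---|---|
| 0.833 | 33.6 | 1.00 | 28.2 | 0.417 | 25.6 | 1.00 | 44.7 |
| 1.50 | 51.7 | 2.00 | 46.9 | 1.33 | 62.7 | 2.00 | 72.1 |
| 2.50 | 67.7 | 3.00 | 60.9 | 2.00 | 74.0 | 3.00 | 87.0 |
| 3.00 | 73.7 | 4.00 | 69.9 | 3.00 | 82.3 | 4.00 | 92.5 |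
| 4.00 | 79.8 | 5.00 | 75.5 | 5.00 | 88.1 | 5.00 | 94.8 |

(readings scatter by 0.5 percentage points)

1. the flask that comes out highest in amount of product, in percent of the starting material charged, or "all alike" when all lie within 1.5 percentage points (winter / noon / dawn / midnight / all alike)
2. product at the end, in percent of the starting material charged, winter
3. product at the end, in percent of the starting material charged, noon
4. product at the end, in percent of the starting material charged, dawn
5. product at the end, in percent of the starting material charged, midnight

- the numbers in the tables scatter by 0.5 percentage points (one standard deviation)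

The scatter of 0.5 percentage points matters little here, being small against the gap between elm and ash at 4.00 h. The charge of second substrate matters: alder's doubled charge adds 13 points over elm at 4.00 h. But all four flasks receive 1.10 equiv in the end, so the size of that charge does not separate them, though winter receives it by feed. The loading matters more subtly: ash's lower loading costs 9.9 points at 4.00 h, yet time can stand in for it. Hence one number must be known well, the equivalent time, meaning clock time multiplied by the loading over elm's loading. In elm, ash and cedar, all batch runs with one charge of second substrate, the product can be read against it (Selwyn's test). Cedar at 2.00 h has 2.95 h of it and reads 74.0%, while elm at 3.00 h reads 73.7%. Near the end, elm's last hour adds 6.1 points. Each recipe here holds 4.00 h on paper, so my own reckoning sets dawn at elm's 79.8%. It gives the fed flasks no number, since no fed run stands among the readings.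

The forecast says dawn comes highest, with winter 76.3%, noon 76%, dawn 80% and midnight 76%, and argues “I see no substrate inhibition, so feeding has nothing to gain”.

The flasks give winter 73.7%, noon 66.5%, dawn 79.8% and midnight 61.7%, so dawn is highest. Noon and midnight fall 9.5 points and 14 points below the forecast.

    2 enzyme → spent catalyst A (k = 17000 /M/min)
    starting material + enzyme ⇌ starting complex (K = 10.0 /M, k = 48000 /M/min)
    second substrate + starting complex ⇌ ternary complex (K = 84.0 /M, k = 77000 /M/min)
    enzyme ⇌ dormant form (K = 0.350, k = 0.0110 /min)
    ternary complex → enzyme + product (k = 1200 /min)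
    second substrate + starting complex → spent catalyst B (k = 0.0470 /M/min)

Midnight's 61.7% lies near ash's reading of 60.9% at 3.00 h, an equivalent time of 2.02 h, so, read against that batch run, midnight worked about half of its 4.00 h. A neighbour, midnight with 0.0016 mol% of enzyme, gives 70.0%, close to ash's 69.9% at 4.00 h: read the same way, 2.69 h worked of 6.74 h, a share of 39.9%. The largest single effect on midnight's shortfall against dawn is the conversion of 2 enzyme into spent catalyst A: struck out, the gap from dawn to midnight shrinks from 18 points to 3.5 points.

The runs were computed for an exercise; noise was put on by code.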